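**Strategy**

The benzene ring of the chroman (C4a–C5–C6–C7–C8–C8a) is built, not bought. Its three oxygens (C5–OH, C7–OMe, ring O1 on C8a) alternate with three carbon substituents, the pattern a cyclobutenone–siloxyalkyne benzannulation delivers directly. The precursors are a 3-methoxy-2-prenylcyclobutenone carrying the (R)-propyl ester arm on its sp3 carbon and a triisopropylsilyl ynol ether carrying the silyl-protected (2R,3R) carbinol chain. Heating them forges C4a–C5 and C8–C8a, re-forms C5–C6 and should give the hexasubstituted phenol with all three oxygens differentiated. A temporary lactone on the C5 oxygen then lets only the C8a oxygen close the dihydropyran by Mitsunobu inversion.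

Key step: step 9

Assumption: the quinidine-derived catalyst (DHQD)2AQN is taken to give the (S) half-ester 11; if the sense of induction proves opposite, the quinine-derived pseudoenantiomer (DHQ)2AQN replaces it with nothing else changed.

Assumption: 3-propylglutaric anhydride 10 is taken as a catalogue compound; otherwise it is one Ac2O dehydration away from 3-propylglutaric acid.

**Route**

Step 1
Reactants: 1 (2R,3R)-2,3-epoxybutane; 2 1-(trimethylsilyl)propyne
Product: 4 (2R,3R)-3-methyl-6-(trimethylsilyl)hex-5-yn-2-ol, via lithiated silylpropyne 3 (not isolated)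
Conditions: 2, n-BuLi, THF, −78 → −20 °C; then BF3·OEt2, 1, −78 °C; aq. NH4Cl
Reagents that add atoms: none
Why: Propargylic lithiation of 2 and BF3-assisted SN2 epoxide opening (the two epoxide carbons are equivalent by C2 symmetry) should set the methyl-bearing centre (R) by inversion at the attacked carbon, while the carbinol centre keeps the (R) configuration of the epoxide.

Step 2
Reactants: 4 (2R,3R)-3-methyl-6-(trimethylsilyl)hex-5-yn-2-ol
Product: 5 tert-butyl(dimethyl){[(2R,3R)-3-methyl-6-(trimethylsilyl)hex-5-yn-2-yl]oxy}silane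
Conditions: TBSCl, imidazole, DMF, rt
Reagents that add atoms: tert-butyldimethylsilyl chloride, CC(C)(C)[Si](C)(C)Cl
Why: Standard O-silylation of a secondary alcohol, which touches no stereocentre and gives an ether that survives the basic and thermal steps up to the fluoride deprotection.

Step 3
Reactants: 5 tert-butyl(dimethyl){[(2R,3R)-3-methyl-6-(trimethylsilyl)hex-5-yn-2-yl]oxy}silane
Product: 6 tert-butyl(dimethyl){[(2R,3R)-3-methylhex-5-yn-2-yl]oxy}silane
Conditions: K2CO3, MeOH, rt
Reagents that add atoms: none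
Why: Methoxide-induced protiodesilylation of the alkynylsilane should free the terminal alkyne while the secondary TBS ether stays intact.

Step 4
Reactants: 6 tert-butyl(dimethyl){[(2R,3R)-3-methylhex-5-yn-2-yl]oxy}silane
Product: 9 (4R,5R)-5-(tert-butyldimethylsilyloxy)-4-methyl-1-(triisopropylsilyloxy)hex-1-yne, via lithium acetylide 7 (not isolated), via lithium ynolate 8 (not isolated)
Conditions: n-BuLi, THF, −78 °C; LiOOtBu (from t-BuOOH and LiN(SiMe3)2), −78 → 0 °C; TIPSOTf, −78 → 0 °C
Reagents that add atoms: tert-butyl hydroperoxide, CC(C)(C)OO; triisopropylsilyl trifluoromethanesulfonate, CC(C)[Si](OS(=O)(=O)C(F)(F)F)(C(C)C)C(C)C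
Why: Electrophilic oxygen transfer from lithium tert-butyl peroxide to the acetylide (acetylide oxidation to the ynolate) followed by O-silylation with the bulky silyl triflate is an established one-pot route to triisopropylsilyl ynol ethers, and both stereocentres are remote from the reacting carbons.

Step 5
Reactants: 10 3-propylglutaric anhydride
Product: 11 (3S)-3-(2-methoxy-2-oxoethyl)hexanoic acid
Conditions: MeOH, (DHQD)2AQN [1,4-bis(dihydroquinidin-9-O-yl)anthraquinone] (cat.), Et2O, −40 °C
Reagents that add atoms: methanol, CO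
Why: Cinchona-alkaloid-catalysed desymmetrising methanolysis of the prochiral anhydride, in which the chiral amine acts as a general base and selects one of the two enantiotopic carbonyls, should set the single stereocentre of this fragment as (S).

Step 6
Reactants: 12 chloroacetaldehyde dimethyl acetal; 13 prenyl bromide (1-bromo-3-methylbut-2-ene)
Product: 15 1-methoxy-5-methylhex-4-en-1-yne, via lithium methoxyacetylide 14 (not isolated)
Conditions: LiNEt2 (3 equiv, from Et2NH and n-BuLi), THF, 0 °C; then 13, DMPU, −78 °C → rt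
Reagents that add atoms: none
Why: Three equivalents of amide base should effect elimination of methanol, dehydrochlorination and deprotonation to the lithium alkoxyacetylide, which is then alkylated at carbon by the primary allylic bromide (alkoxyacetylide SN2 alkylation).

Step 7
Reactants: 11 (3S)-3-(2-methoxy-2-oxoethyl)hexanoic acid
Product: 16 methyl (3R)-3-(2-chloro-2-oxoethyl)hexanoate
Conditions: (COCl)2, DMF (cat.), CH2Cl2, 0 °C → rt; evaporate
Reagents that add atoms: oxalyl chloride, O=C(Cl)C(=O)Cl
Why: Standard acid chloride formation through the chloroiminium made from DMF leaves the methyl ester alone, and the stereocentre, β to both carbonyls, cannot epimerise (the descriptor becomes R only because COCl outranks CO2Me).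

Step 8
Reactants: 16 methyl (3R)-3-(2-chloro-2-oxoethyl)hexanoate; 15 1-methoxy-5-methylhex-4-en-1-yne
Product: 18 methyl (3R)-3-[2-methoxy-3-(3-methylbut-2-enyl)-4-oxocyclobut-2-en-1-yl]hexanoate (both epimers at the ring CH), via aldoketene 17 (not isolated)
Conditions: 15 (1.5 equiv), Et3N, CH2Cl2, 40 °C, slow addition of 16
Reagents that add atoms: none
Why: Amine dehydrochlorination should give the aldoketene, which is trapped in a ketene–alkoxyalkyne [2+2] cycloaddition whose regiochemistry is fixed by the alkyne carbon β to OMe bonding to the ketene carbonyl; the ring CH centre forms without control, which is harmless because step 9 destroys it.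

Step 9
Reactants: 18 methyl (3R)-3-[2-methoxy-3-(3-methylbut-2-enyl)-4-oxocyclobut-2-en-1-yl]hexanoate; 9 (4R,5R)-5-(tert-butyldimethylsilyloxy)-4-methyl-1-(triisopropylsilyloxy)hex-1-yne
Product: 23 methyl (3R)-3-{3-[(2R,3R)-3-(tert-butyldimethylsilyloxy)-2-methylbutyl]-2-hydroxy-6-methoxy-5-(3-methylbut-2-enyl)-4-(triisopropylsilyloxy)phenyl}hexanoate, via vinylketene 19 (not isolated), via 4-vinylcyclobutenone 20 (not isolated), via dienylketene 21 (not isolated), via cyclohexadienone 22 (not isolated)
Conditions: PhMe, 110 °C, sealed tube (18 in slight excess)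
Reagents that add atoms: none
Why: Conrotatory 4π opening of 18 (carbonyl–CH bond, the arm rotating outward) should give vinylketene 19, which undergoes a regiospecific [2+2] cycloaddition with 9 (the alkyne carbon β to oxygen bonds to the ketene carbonyl, the silyloxy carbon to the prenyl-bearing carbon) to give 20. A second 4π opening gives dienylketene 21, and the benzene ring closes by a thermal disrotatory 6π electrocyclisation (ketene carbon onto the CH terminus, re-forming C5–C6) followed by tautomerisation of dienone 22 to the phenol, the transient four-membered ring of 20 having been closed by the [2+2] event. This is the Danheiser benzannulation of a cyclobutenone with a siloxyalkyne, applied here to a 3-alkoxy-2,4-dialkyl member of that class. No stereocentre is created: the sp3 ring carbons of 18, 20 and 22 vanish on aromatisation, and the three existing centres are spectators because the propyl-bearing one is not enolisable and the carbinol is silylated. The only selectivity required is the orientation of the ketene–alkyne cycloaddition, which the polarisation of the ynol ether fixes so that OTIPS lands on C8a between prenyl-bearing C8 and chain-bearing C4a while the ketene oxygen becomes the free C5–OH. Outward rotation keeps the C–H of the arm away from the ketene (no 1,5-hydrogen shift), and the two ortho substituents of the new phenol should slow its acylation by 19.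

Step 10
Reactants: 23 methyl (3R)-3-{3-[(2R,3R)-3-(tert-butyldimethylsilyloxy)-2-methylbutyl]-2-hydroxy-6-methoxy-5-(3-methylbut-2-enyl)-4-(triisopropylsilyloxy)phenyl}hexanoate
Product: 24 (4R)-8-[(2R,3R)-3-(tert-butyldimethylsilyloxy)-2-methylbutyl]-5-methoxy-6-(3-methylbut-2-enyl)-4-propyl-7-(triisopropylsilyloxy)-3,4-dihydro-2H-chromen-2-one
Conditions: camphorsulfonic acid (cat.), PhMe, 4 Å MS, 80 °C (crude 23 can be used)
Reagents that add atoms: none
Why: Acid-catalysed intramolecular transesterification (lactonisation) can involve only the C5–OH, the other neighbour of the arm being OMe, and it masks that phenol as a six-membered aryl lactone while the prenyl group, flanked by two protected oxygens, has no free phenol to cyclise onto.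

Step 11
Reactants: 24 (4R)-8-[(2R,3R)-3-(tert-butyldimethylsilyloxy)-2-methylbutyl]-5-methoxy-6-(3-methylbut-2-enyl)-4-propyl-7-(triisopropylsilyloxy)-3,4-dihydro-2H-chromen-2-one
Product: 25 (4R)-7-hydroxy-8-[(2R,3R)-3-hydroxy-2-methylbutyl]-5-methoxy-6-(3-methylbut-2-enyl)-4-propyl-3,4-dihydro-2H-chromen-2-one
Conditions: Bu4NF, AcOH, THF, 0 °C → rt
Reagents that add atoms: none
Why: Fluoride desilylation should remove the aryl TIPS and the alkyl TBS group together, the acetic acid buffer keeping the phenoxide from opening the aryl lactone and the medium non-acidic so that the freed phenol does not add to the neighbouring prenyl alkene.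

Step 12
Reactants: 25 (4R)-7-hydroxy-8-[(2R,3R)-3-hydroxy-2-methylbutyl]-5-methoxy-6-(3-methylbut-2-enyl)-4-propyl-3,4-dihydro-2H-chromen-2-one
Product: 27 (4R,8S,9R)-5-methoxy-8,9-dimethyl-6-(3-methylbut-2-enyl)-4-propyl-3,4,9,10-tetrahydro-2H,8H-pyrano[2,3-f]chromen-2-one, via alkoxyphosphonium phenoxide 26 (not isolated)
Conditions: PPh3, DIAD, THF, 0 °C → rt
Reagents that add atoms: none
Why: Intramolecular Mitsunobu etherification, in which the only acidic OH displaces the activated secondary carbinol in a 6-exo-tet SN2 closure, should invert that centre from R to S and so give the trans-2,3-dimethyl dihydropyran, the neighbouring methyl-bearing centre being untouched.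

Step 13
Reactants: 27 (4R,8S,9R)-5-methoxy-8,9-dimethyl-6-(3-methylbut-2-enyl)-4-propyl-3,4,9,10-tetrahydro-2H,8H-pyrano[2,3-f]chromen-2-one
Product: 29 (3R)-3-[(2S,3R)-5-hydroxy-7-methoxy-2,3-dimethyl-8-(3-methylbut-2-enyl)-3,4-dihydro-2H-chromen-6-yl]hexanoic acid (CNP0275989.1), via dilithium carboxylate phenoxide 28 (not isolated)
Conditions: LiOH, THF/H2O, 0 °C; then 1 M HCl to pH 4 at 0 °C, cold extraction
Reagents that add atoms: lithium hydroxide, [Li+].[OH-]
Why: Saponification of the aryl lactone is fast and touches no stereocentre (the benzylic one is β to the carbonyl), and cold, mild acidification should release the hydroxy acid without relactonisation or acid-induced reaction of the prenyl group, which now has no free ortho phenol.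

**Compound list**

1 | (2R,3R)-2,3-epoxybutane | C[C@H]1O[C@@H]1C | starting material
2 | 1-(trimethylsilyl)propyne | CC#C[Si](C)(C)C | starting material
3 | 3-lithio-1-(trimethylsilyl)prop-1-yne | [Li]CC#C[Si](C)(C)C | intermediate (not isolated)
4 | (2R,3R)-3-methyl-6-(trimethylsilyl)hex-5-yn-2-ol | C[C@@H](O)[C@H](C)CC#C[Si](C)(C)C | intermediate
5 | tert-butyl(dimethyl){[(2R,3R)-3-methyl-6-(trimethylsilyl)hex-5-yn-2-yl]oxy}silane | C[C@@H](O[Si](C)(C)C(C)(C)C)[C@H](C)CC#C[Si](C)(C)C | intermediate
6 | tert-butyl(dimethyl){[(2R,3R)-3-methylhex-5-yn-2-yl]oxy}silane | C[C@@H](O[Si](C)(C)C(C)(C)C)[C@H](C)CC#C | intermediate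
7 | lithium acetylide of 6 | C[C@@H](O[Si](C)(C)C(C)(C)C)[C@H](C)CC#C[Li] | intermediate (not isolated)
8 | lithium ynolate derived from 7 | C[C@@H](O[Si](C)(C)C(C)(C)C)[C@H](C)CC#CO[Li] | intermediate (not isolated)
9 | (4R,5R)-5-(tert-butyldimethylsilyloxy)-4-methyl-1-(triisopropylsilyloxy)hex-1-yne | C[C@@H](O[Si](C)(C)C(C)(C)C)[C@H](C)CC#CO[Si](C(C)C)(C(C)C)C(C)C | intermediate
10 | 3-propylglutaric anhydride | CCCC1CC(=O)OC(=O)C1 | starting material
11 | (3S)-3-(2-methoxy-2-oxoethyl)hexanoic acid | CCC[C@H](CC(=O)OC)CC(=O)O | intermediate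
12 | chloroacetaldehyde dimethyl acetal | COC(CCl)OC | starting material
13 | prenyl bromide (1-bromo-3-methylbut-2-ene) | CC(C)=CCBr | starting material
14 | lithium methoxyacetylide | COC#C[Li] | intermediate (not isolated)
15 | 1-methoxy-5-methylhex-4-en-1-yne | COC#CCC=C(C)C | intermediate
16 | methyl (3R)-3-(2-chloro-2-oxoethyl)hexanoate | CCC[C@H](CC(=O)OC)CC(=O)Cl | intermediate
17 | methyl (3R)-3-(2-oxoethenyl)hexanoate (aldoketene) | CCC[C@H](CC(=O)OC)C=C=O | intermediate (not isolated)
18 | methyl (3R)-3-[2-methoxy-3-(3-methylbut-2-enyl)-4-oxocyclobut-2-en-1-yl]hexanoate, epimers at the ring CH (cyclobutenone numbering: C1 carbonyl, C2 prenyl, C3 OMe, C4 arm) | CCC[C@H](CC(=O)OC)C1C(=O)C(CC=C(C)C)=C1OC | intermediate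
19 | methyl (3R)-3-[(1Z)-2-methoxy-3-(3-methylbut-2-enyl)-4-oxobuta-1,3-dienyl]hexanoate (vinylketene, arm anti to the ketene carbon) | CCC[C@H](CC(=O)OC)/C=C(OC)/C(CC=C(C)C)=C=O | intermediate (not isolated)
20 | 4-vinylcyclobutenone: cyclobut-2-enone with the (2R,3R)-3-(TBSO)-2-methylbutyl chain on C2, OTIPS on C3, and prenyl plus the (Z)-1-methoxyalkenyl arm on quaternary C4 (C4 epimers) | CCC[C@H](CC(=O)OC)/C=C(OC)/C1(CC=C(C)C)C(=O)C(C[C@@H](C)[C@@H](C)O[Si](C)(C)C(C)(C)C)=C1O[Si](C(C)C)(C(C)C)C(C)C | intermediate (not isolated)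
21 | dienylketene O=C=C(chain)–C(OTIPS)=C(prenyl)–C(OMe)=CH–arm | CCC[C@H](CC(=O)OC)/C=C(OC)/C(CC=C(C)C)=C(O[Si](C(C)C)(C(C)C)C(C)C)\C(C[C@@H](C)[C@@H](C)O[Si](C)(C)C(C)(C)C)=C=O | intermediate (not isolated)
22 | cyclohexa-2,4-dienone tautomer of 23 (epimers at the ring CH) | O=C1C(C[C@@H](C)[C@@H](C)O[Si](C)(C)C(C)(C)C)=C(O[Si](C(C)C)(C(C)C)C(C)C)C(CC=C(C)C)=C(OC)C1[C@H](CCC)CC(=O)OC | intermediate (not isolated)
23 | methyl (3R)-3-{3-[(2R,3R)-3-(tert-butyldimethylsilyloxy)-2-methylbutyl]-2-hydroxy-6-methoxy-5-(3-methylbut-2-enyl)-4-(triisopropylsilyloxy)phenyl}hexanoate | CCC[C@H](CC(=O)OC)c1c(O)c(C[C@@H](C)[C@@H](C)O[Si](C)(C)C(C)(C)C)c(O[Si](C(C)C)(C(C)C)C(C)C)c(CC=C(C)C)c1OC | intermediate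
24 | (4R)-8-[(2R,3R)-3-(tert-butyldimethylsilyloxy)-2-methylbutyl]-5-methoxy-6-(3-methylbut-2-enyl)-4-propyl-7-(triisopropylsilyloxy)-3,4-dihydro-2H-chromen-2-one | CCC[C@@H]1CC(=O)Oc2c(C[C@@H](C)[C@@H](C)O[Si](C)(C)C(C)(C)C)c(O[Si](C(C)C)(C(C)C)C(C)C)c(CC=C(C)C)c(OC)c12 | intermediate
25 | (4R)-7-hydroxy-8-[(2R,3R)-3-hydroxy-2-methylbutyl]-5-methoxy-6-(3-methylbut-2-enyl)-4-propyl-3,4-dihydro-2H-chromen-2-one | CCC[C@@H]1CC(=O)Oc2c(C[C@@H](C)[C@@H](C)O)c(O)c(CC=C(C)C)c(OC)c12 | intermediate
26 | alkoxytriphenylphosphonium phenoxide of 25 (zwitterion) | CCC[C@@H]1CC(=O)Oc2c(C[C@@H](C)[C@@H](C)O[P+](c3ccccc3)(c3ccccc3)c3ccccc3)c([O-])c(CC=C(C)C)c(OC)c12 | intermediate (not isolated)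
27 | (4R,8S,9R)-5-methoxy-8,9-dimethyl-6-(3-methylbut-2-enyl)-4-propyl-3,4,9,10-tetrahydro-2H,8H-pyrano[2,3-f]chromen-2-one | CCC[C@@H]1CC(=O)Oc2c3c(c(CC=C(C)C)c(OC)c12)O[C@@H](C)[C@H](C)C3 | intermediate
28 | dilithium carboxylate phenoxide of the target | CCC[C@H](CC(=O)[O-])c1c([O-])c2c(c(CC=C(C)C)c1OC)O[C@@H](C)[C@H](C)C2.[Li+].[Li+] | intermediate (not isolated)
29 | (3R)-3-[(2S,3R)-5-hydroxy-7-methoxy-2,3-dimethyl-8-(3-methylbut-2-enyl)-3,4-dihydro-2H-chromen-6-yl]hexanoic acid (CNP0275989.1) | CCC[C@H](CC(=O)O)c1c(O)c2c(c(CC=C(C)C)c1OC)O[C@@H](C)[C@H](C)C2 | target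

**Count and risks**

Total step count: 13. Longest linear sequence: 9 steps (steps 1, 2, 3, 4, 9, 10, 11, 12, 13).

Steps most likely to fail:

Step 9. The fully substituted, donor-stabilised cyclobutenone 18 may open too slowly, so that thermal rearrangement of siloxyalkyne 9 to a silylketene, or acylation of the phenol by the vinylketene, takes over. The fallback makes the same vinylketene 19 at room temperature from an acyclic precursor; it sets out from acid chloride 16 and rejoins the route at phenol 23.
- Addition of 16 to excess lithium enolate of tert-butyl acetate (THF, −78 °C, crossed Claisen condensation) should give 1-tert-butyl 7-methyl (5S)-3-oxo-5-propylheptanedioate F1.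
- C-alkylation with prenyl bromide 13 (K2CO3, acetone) should give 1-tert-butyl 7-methyl (5S)-2-(3-methylbut-2-enyl)-3-oxo-5-propylheptanedioate F2.
- O-methylation of its potassium enolate (KN(SiMe3)2, DMPU/THF, MeOTf) should give 1-tert-butyl 7-methyl (5S)-3-methoxy-2-(3-methylbut-2-enyl)-5-propylhept-2-enedioate F3.
- Selective cleavage of the tert-butyl ester (Me3SiOTf, 2,6-lutidine, CH2Cl2, then water) should give (5S)-3-methoxy-5-(2-methoxy-2-oxoethyl)-2-(3-methylbut-2-enyl)oct-2-enoic acid F4.
- 1-Chloro-N,N,2-trimethylprop-1-en-1-amine under neutral conditions should give (5S)-3-methoxy-5-(2-methoxy-2-oxoethyl)-2-(3-methylbut-2-enyl)oct-2-enoyl chloride F5.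
- Et3N then removes HCl across the enoyl system (1,4-elimination) in the presence of 9; vinylketene 19 is trapped as 20, and gentle warming (60–80 °C) should complete the cascade to 23.

Step 8. Amine-catalysed dimerisation or oligomerisation of the monosubstituted ketene 17 may outrun its cycloaddition to the internal alkyne. The fallback generates the ketene without amine; it sets out from acid chloride 16 and rejoins the route at cyclobutenone 18.
- α-Bromination (NBS, HBr cat., 1,2-dichloroethane, 70 °C, Hell–Volhard–Zelinsky type; only the acid chloride enolises) should give methyl (3R)-3-(1-bromo-2-chloro-2-oxoethyl)hexanoate F6.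
- Slow addition of F6 to zinc–copper couple and alkyne 15 in Et2O/DME (reductive dehalogenation to 17 at low stationary concentration, DME binding the zinc halide) should give 18.

Step 12. The activated secondary carbinol, next to a methyl-branched carbon, may eliminate to the alkene faster than the hindered phenoxide displaces it. The fallback separates activation from displacement; it sets out from lactone 24 and rejoins the route at tricyclic lactone 27.
- Aqueous HF in MeCN at 0 °C should cleave the alkyl TBS ether and leave the aryl TIPS ether, giving (4R)-8-[(2R,3R)-3-hydroxy-2-methylbutyl]-5-methoxy-6-(3-methylbut-2-enyl)-4-propyl-7-(triisopropylsilyloxy)-3,4-dihydro-2H-chromen-2-one F7.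
- MsCl and Et3N (CH2Cl2, 0 °C) should give (2R,3R)-3-methyl-4-[(4R)-5-methoxy-6-(3-methylbut-2-enyl)-2-oxo-4-propyl-7-(triisopropylsilyloxy)-3,4-dihydro-2H-chromen-8-yl]butan-2-yl methanesulfonate F8.
- Bu4NF in THF then unmasks the phenoxide, which displaces the mesylate in a 6-exo-tet SN2 reaction with inversion to give 27.

Further compounds
F1 | step 9 | 1-tert-butyl 7-methyl (5S)-3-oxo-5-propylheptanedioate | CCC[C@H](CC(=O)OC)CC(=O)CC(=O)OC(C)(C)C
F2 | step 9 | 1-tert-butyl 7-methyl (5S)-2-(3-methylbut-2-enyl)-3-oxo-5-propylheptanedioate (epimers at C2) | CCC[C@H](CC(=O)OC)CC(=O)C(CC=C(C)C)C(=O)OC(C)(C)C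
F3 | step 9 | 1-tert-butyl 7-methyl (5S)-3-methoxy-2-(3-methylbut-2-enyl)-5-propylhept-2-enedioate (alkene isomers) | CCC[C@H](CC(=O)OC)CC(OC)=C(CC=C(C)C)C(=O)OC(C)(C)C
F4 | step 9 | (5S)-3-methoxy-5-(2-methoxy-2-oxoethyl)-2-(3-methylbut-2-enyl)oct-2-enoic acid | CCC[C@H](CC(=O)OC)CC(OC)=C(CC=C(C)C)C(=O)O
F5 | step 9 | (5S)-3-methoxy-5-(2-methoxy-2-oxoethyl)-2-(3-methylbut-2-enyl)oct-2-enoyl chloride | CCC[C@H](CC(=O)OC)CC(OC)=C(CC=C(C)C)C(=O)Cl
F6 | step 8 | methyl (3R)-3-(1-bromo-2-chloro-2-oxoethyl)hexanoate (epimers at the CHBr carbon) | CCC[C@H](CC(=O)OC)C(Br)C(=O)Cl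
F7 | step 12 | (4R)-8-[(2R,3R)-3-hydroxy-2-methylbutyl]-5-methoxy-6-(3-methylbut-2-enyl)-4-propyl-7-(triisopropylsilyloxy)-3,4-dihydro-2H-chromen-2-one | CCC[C@@H]1CC(=O)Oc2c(C[C@@H](C)[C@@H](C)O)c(O[Si](C(C)C)(C(C)C)C(C)C)c(CC=C(C)C)c(OC)c12
F8 | step 12 | (2R,3R)-3-methyl-4-[(4R)-5-methoxy-6-(3-methylbut-2-enyl)-2-oxo-4-propyl-7-(triisopropylsilyloxy)-3,4-dihydro-2H-chromen-8-yl]butan-2-yl methanesulfonate | CCC[C@@H]1CC(=O)Oc2c(C[C@@H](C)[C@@H](C)OS(C)(=O)=O)c(O[Si](C(C)C)(C(C)C)C(C)C)c(CC=C(C)C)c(OC)c12
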